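## The problem

The target 18 is a linear phlorotannin pentamer in which five benzene rings, A to E, are joined only through four diaryl ether oxygens and carry thirteen free phenolic hydroxyls. It has no stereocentre, so the whole task is positional: which oxygen on which ring becomes an ether and which stays a phenol. Ring A carries its ether at a carbon between two hydroxyls, ring B has ethers at C1 and C4 with C4 between two hydroxyls, and ring C is pentaoxygenated with its two ether oxygens on the adjacent carbons C1 and C6, which are hindered, electron-rich and cannot serve as electrophiles in an uncatalysed substitution. Rings C and E are pyrogallols and ring D is a catechol, so the free polyphenol is oxidised rapidly by air in base and can be released only in the last step, under acid, after all base-mediated ether formation has been done on protected material. The hardest bond is the ether between rings C and D, because the ring C oxygen at C6 lies between the ring B ether and an oxygenated carbon. The enabling feature is ring D: its ether oxygens at C1 (to ring C) and C5 (to ring E) are para and ortho to the C4 hydroxyl, and C2 and C6 carry hydrogen. If C4 begins as a nitro group, both ether carbons become electrophiles for phenoxides, and the nitro group is exchanged for the hydroxyl afterwards. The same relationship holds in ring B (C4 hydroxyl para to C1) and ring C (C6 hydroxyl ortho to C1), where a formyl group can play the part of the nitro group.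

## Retrosynthesis

**18 from 17.** The twelve O–methyl bonds are cut last. Methyl is chosen over benzyl because the building blocks are available as methyl ethers and because benzyl ethers would not survive the hydrogenation of the nitro group. Precursor 17 is the dodecamethyl ether with one free hydroxyl at C4 of ring D; it should be stable to air and to chromatography. The forward step must cleave twelve alkyl aryl ethers and leave four diaryl ethers intact, without base or oxidant.

**17 from 14 by way of 15.** The C4–O bond of ring D is traced back to a C4–N bond: phenol 17 from aniline 15 through diazonium salt 16, and 15 from nitro compound 14. This leaves on ring D the one group that can activate both of its ether carbons. The forward steps must reduce a hindered nitro group without touching aryl ethers, and must replace a diazonium group by hydroxyl faster than the aryl intermediate cyclises onto ring E.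

**14 from 10, 11 and 12.** The C1–O and C5–O bonds of ring D are cut on the ring D side. The neighbouring cuts are worse. Cutting on the ring C side would make C6 of ring C the electrophile, and its only free position (C2) is meta to C6, so no activating group can be placed. Cutting on the ring E side gives an unactivated 3,4,5-trioxygenated electrophile. The chosen cut turns the pentamer into the A–B–C phenol 10 and two catalogue compounds, 1,5-difluoro-3-methoxy-2-nitrobenzene 11 and 3,4,5-trimethoxyphenol 12. The forward reaction must place the phenoxide of 10 at the fluorine para to nitro, giving monofluoride 13, and then the phenoxide of 12 at the fluorine ortho to nitro, one after the other in one flask.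

**10 from 5 and 7 by way of 8.** The C6 hydroxyl of ring C is traced to a formyl group (phenol 10 from aldehyde 8 by Baeyer–Villiger oxidation). The C1–O bond of ring C is then cut, with ring C as the electrophile 7 (fluorine ortho to the formyl group) and the A–B phenol 5 as the nucleophile. The opposite polarity would need an electrophile at C4 of ring B, which lies between two methoxy groups and cannot be activated. The formyl group does for ring C what nitro does for ring D, but becomes the hydroxyl in one operation.

**7 from 6.** The bond between ring C and the formyl carbon is cut. 5-Fluoro-1,2,3-trimethoxybenzene 6 has two ring hydrogens that are equivalent by symmetry, each between fluorine and a methoxy group, so formylation can give only one isomer.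

**5 from 1 and 2 by way of 3.** The same pair of operations builds the A–B ether: phenol 5 from aldehyde 3 by Baeyer–Villiger oxidation, and 3 from 2,4,6-trimethoxyphenol 1 and 4-fluoro-2,6-dimethoxybenzaldehyde 2. The formyl group of 2 is para to fluorine and lies between the two methoxy groups that end up beside the new hydroxyl.

## Roads not taken

Alternative 1: ring A would be built by a double Claisen condensation.
- Cut: the C1–C6 and C3–C4 bonds of ring A.
- Forward key step: dimethyl 2-[4-(benzyloxy)-3,5-dimethoxyphenoxy]propanedioate A2 and dimethyl 3-oxopentanedioate A3 would condense under sodium methoxide. The two methylene carbons of A3 are acylated in turn by the two ester groups of A2, which closes ring A as dimethyl 5-[4-(benzyloxy)-3,5-dimethoxyphenoxy]-2,4,6-trihydroxybenzene-1,3-dicarboxylate A1.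
- Merits: this is the only plan that makes a ring of the target from acyclic material. Ring A is symmetric, so there is no regiochemical question. A3 is a catalogue compound. The ring arrives with free hydroxyls, which would reduce the final deprotection from twelve ethers to nine.
- Weak points: A1 solves only the A–B end, where the chosen plan needs two steps from catalogue compounds, and A2 must itself first be prepared from a protected ring B phenol. Both ester groups of A1 must be removed, the benzyl group taken off, and the three free hydroxyls protected again, since they would compete as nucleophiles in every later etherification. The advantage of the free phenols is thus given back.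
- Comparison: this road is equal to the chosen plan in regiochemical certainty, clearly longer, and silent on the difficult bond between rings C and D.

Alternative 2: ring C would be built by squarate ring expansion.
- Cut: the C6–C1 bond of ring C, at the stage of a hydroquinone.
- Forward key step: dimethyl squarate A6 would take up, at one carbonyl, a lithiated 2-aryloxyvinyl unit bearing rings A and B. This gives racemic 4-hydroxy-2,3-dimethoxy-4-[(E)-2-{2,6-dimethoxy-4-(2,4,6-trimethoxyphenoxy)phenoxy}ethenyl]cyclobut-2-en-1-one A5. Thermolysis of A5 opens the four-membered ring to a dienylketene, which closes by 6π electrocyclisation and tautomerises to 5-[2,6-dimethoxy-4-(2,4,6-trimethoxyphenoxy)phenoxy]-2,3-dimethoxybenzene-1,4-diol A4.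
- Merits: all five oxygens of ring C are placed by the mechanism under neutral thermal conditions, and A6 is a catalogue compound. The road avoids the substitution on a fluoroaldehyde that carries a para methoxy group, which is step 4 of the chosen route and one of its slower steps. In that respect this road is better.
- Weak points: a vinyl-lithium with an aryloxy group on the β carbon tends to eliminate aryloxide before it can add to A6. The vinyl ether must itself be made from phenol 5 in several steps. The two hydroquinone hydroxyls of A4 must be told apart, and the less hindered one methylated, before the material converges on phenol 10.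
- Comparison: this is a longer way to 10 and still needs the ring D chemistry of the chosen plan. The chosen plan sets against it two steps from 5 to 10 and a well-precedented fallback through nitro activation.

Alternative 3: ring D would be built by Danheiser benzannulation.
- Cut: three C–C bonds of ring D (C1–C6, C4–C5 and C1–C2).
- Forward key step: heating 2,3-dimethoxycyclobut-2-en-1-one A8 with 5-(ethynyloxy)-1,2,3-trimethoxybenzene A9 would open A8 to a vinylketene. This adds to the alkyne of A9 in a [2+2] sense, and the adduct opens to a dienylketene that electrocyclises. The product is 3,4-dimethoxy-5-(3,4,5-trimethoxyphenoxy)phenol A7.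
- Merits: A7 carries the ether between rings D and E and the C4 oxygen of ring D from the start. The nitro reduction and the diazonium hydroxylation of the chosen route are not needed, and there is no para/ortho question. In these two respects this road is better.
- Weak points: the free hydroxyl of A7 is at C1 of ring D, so ring C would have to be the electrophile at C6. That means a copper-mediated coupling with a di-ortho-substituted, electron-rich aryl halide, the least reliable class of diaryl ether formation. Neither A8 nor A9 is a catalogue compound, and aryl ethynyl ethers such as A9 are labile.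
- Comparison: the chosen plan accepts two functional-group steps on ring D. In return ring C reacts as the nucleophile, which is the only polarity open to it, and ring D comes from a catalogue compound.

Key step: step 6

## Route

Assumption: 5-fluoro-1,2,3-trimethoxybenzene 6 is taken as a catalogue compound. All ring positions named in the steps follow the ring lettering A to E used above.

Step 1
Reactants: 1 2,4,6-trimethoxyphenol; 2 4-fluoro-2,6-dimethoxybenzaldehyde
Product: 3 2,6-dimethoxy-4-(2,4,6-trimethoxyphenoxy)benzaldehyde
Conditions: K2CO3, DMSO, 110 °C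
Reagents that add atoms: none
Why: SNAr of a phenoxide on a 4-fluorobenzaldehyde; the formyl group para to fluorine takes up the charge of the Meisenheimer complex, and the two methoxy groups sit meta to the reacting carbon, where they do not oppose it.

Step 2
Reactants: 3 2,6-dimethoxy-4-(2,4,6-trimethoxyphenoxy)benzaldehyde
Product: 5 2,6-dimethoxy-4-(2,4,6-trimethoxyphenoxy)phenol, via aryl formate 4 (not isolated)
Conditions: mCPBA, CH2Cl2, 0 °C to rt; after aqueous NaHCO3 wash, K2CO3 (cat.), MeOH, rt
Reagents that add atoms: mCPBA (3-chloroperoxybenzoic acid), SMILES OOC(=O)c1cccc(Cl)c1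
Why: Baeyer–Villiger oxidation of an electron-rich benzaldehyde (Dakin-type); the aryl group with two ortho methoxy groups migrates in preference to hydrogen, and the formate is removed by base-catalysed methanolysis.

Step 3
Reactants: 6 5-fluoro-1,2,3-trimethoxybenzene
Product: 7 6-fluoro-2,3,4-trimethoxybenzaldehyde
Conditions: n-BuLi, THF, −78 °C; DMF, −78 to 0 °C; aq. HCl
Reagents that add atoms: N,N-dimethylformamide, SMILES CN(C)C=O
Why: Directed ortho-lithiation at the position between fluorine and methoxy, followed by formylation with DMF; the two ring hydrogens of 6 are equivalent, so only one aldehyde can form, and at −78 °C the ortho-fluoroaryllithium should not lose LiF.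

Step 4
Reactants: 5 2,6-dimethoxy-4-(2,4,6-trimethoxyphenoxy)phenol; 7 6-fluoro-2,3,4-trimethoxybenzaldehyde
Product: 8 6-[2,6-dimethoxy-4-(2,4,6-trimethoxyphenoxy)phenoxy]-2,3,4-trimethoxybenzaldehyde
Conditions: Cs2CO3, DMSO, 120 °C
Reagents that add atoms: none
Why: SNAr of a phenoxide on a 2-fluorobenzaldehyde; the ortho formyl group stabilises the Meisenheimer complex, and the methoxy group para to fluorine is the middle one of three, twisted out of the ring plane, so it acts mainly as an inductive acceptor.

Step 5
Reactants: 8 6-[2,6-dimethoxy-4-(2,4,6-trimethoxyphenoxy)phenoxy]-2,3,4-trimethoxybenzaldehyde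
Product: 10 6-[2,6-dimethoxy-4-(2,4,6-trimethoxyphenoxy)phenoxy]-2,3,4-trimethoxyphenol, via aryl formate 9 (not isolated)
Conditions: mCPBA, CH2Cl2, 0 °C to rt; after aqueous NaHCO3 wash, K2CO3 (cat.), MeOH, rt
Reagents that add atoms: mCPBA (3-chloroperoxybenzoic acid), SMILES OOC(=O)c1cccc(Cl)c1
Why: Baeyer–Villiger oxidation as in step 2; the migrating carbon lies between an aryloxy and a methoxy group, which favours aryl migration, and methanolysis of the formate frees the C6 hydroxyl of ring C.

Step 6
Reactants: 10 6-[2,6-dimethoxy-4-(2,4,6-trimethoxyphenoxy)phenoxy]-2,3,4-trimethoxyphenol; 11 1,5-difluoro-3-methoxy-2-nitrobenzene; 12 3,4,5-trimethoxyphenol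
Product: 14 1-[2,6-dimethoxy-4-(2,4,6-trimethoxyphenoxy)phenoxy]-3,4,5-trimethoxy-2-[3-methoxy-4-nitro-5-(3,4,5-trimethoxyphenoxy)phenoxy]benzene, via para-substituted monofluoride 13 (not isolated)
Conditions: 10, 11 (1.05 equiv), Cs2CO3, DMSO, 25 °C; then 12 (1.5 equiv), Cs2CO3, 90 °C
Reagents that add atoms: none
Why: Each C–O bond forms by addition–elimination: the phenoxide adds to a fluorine-bearing carbon, the charge of the Meisenheimer complex is taken up by the nitro group, and fluoride leaves. The closest known reaction type is the sequential SNAr of 2,4-difluoronitroarenes with two different phenoxides, run in one pot by order of addition and temperature. No ring is closed and no stereocentre is formed; the selectivity needed is positional, with the ring C phenoxide at the carbon para to nitro (C1 of ring D) and the ring E phenoxide at the ortho carbon (C5). The two fluorines of 11 are electronically alike, each meta to the other and to the methoxy group, so sterics should decide the first stage. The phenoxide of 10 lies between an aryloxy and a methoxy group, and the ortho carbon of 11 lies beside a nitro group that is itself crowded by the methoxy group, whereas the para carbon has hydrogen on both sides. DMSO and the large caesium ion disfavour the contact-ion-pair pathway that delivers a nucleophile to the ortho position. The aryloxy group that enters first donates into the nitro group and lowers the reactivity of 13, so 13 should persist at 25 °C and react with the unhindered 3,4,5-trimethoxyphenoxide only at 90 °C. Near-stoichiometric 11 limits double substitution by 10, and fluoride is a far better leaving group here than methoxide or nitrite.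

Step 7
Reactants: 14 1-[2,6-dimethoxy-4-(2,4,6-trimethoxyphenoxy)phenoxy]-3,4,5-trimethoxy-2-[3-methoxy-4-nitro-5-(3,4,5-trimethoxyphenoxy)phenoxy]benzene
Product: 15 4-{2-[2,6-dimethoxy-4-(2,4,6-trimethoxyphenoxy)phenoxy]-4,5,6-trimethoxyphenoxy}-2-methoxy-6-(3,4,5-trimethoxyphenoxy)aniline
Conditions: H2 (1 atm), 10% Pd/C, EtOAc/EtOH, rt
Reagents that add atoms: none
Why: Catalytic hydrogenation of an aromatic nitro group to the aniline; the molecule contains only methyl aryl and diaryl ethers, which are inert to these conditions.

Step 8
Reactants: 15 4-{2-[2,6-dimethoxy-4-(2,4,6-trimethoxyphenoxy)phenoxy]-4,5,6-trimethoxyphenoxy}-2-methoxy-6-(3,4,5-trimethoxyphenoxy)aniline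
Product: 17 4-{2-[2,6-dimethoxy-4-(2,4,6-trimethoxyphenoxy)phenoxy]-4,5,6-trimethoxyphenoxy}-2-methoxy-6-(3,4,5-trimethoxyphenoxy)phenol, via arenediazonium hydrogensulfate 16 (not isolated)
Conditions: NaNO2, H2SO4, H2O/MeCN, 0 °C; then Cu(NO3)2 (large excess), Cu2O (1 equiv), H2O, rt
Reagents that add atoms: water, SMILES O; sodium nitrite, SMILES [Na+].[O-]N=O (supplies the outer nitrogen of 16 only)
Why: Diazotisation followed by copper-mediated hydroxydediazoniation (Cohen conditions); cuprous ion reduces the diazonium ion to the aryl radical, and the large excess of cupric ion captures it and delivers hydroxyl from water at room temperature, which should outrun cyclisation onto ring E.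

Step 9
Reactants: 17 4-{2-[2,6-dimethoxy-4-(2,4,6-trimethoxyphenoxy)phenoxy]-4,5,6-trimethoxyphenoxy}-2-methoxy-6-(3,4,5-trimethoxyphenoxy)phenol
Product: 18 5-{2-[2,6-dihydroxy-4-(2,4,6-trihydroxyphenoxy)phenoxy]-4,5,6-trihydroxyphenoxy}-3-(3,4,5-trihydroxyphenoxy)benzene-1,2-diol
Conditions: BBr3 (excess), CH2Cl2, −78 °C to rt; H2O, 0 °C; under argon
Reagents that add atoms: none
Why: Lewis-acid cleavage of methyl aryl ethers by BBr3; bromide attacks the methyl carbon of the boron-complexed ether (SN2), which a diaryl ether cannot undergo, and the acidic, oxidant-free work-up protects the pyrogallol and catechol units.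

## Compound list

1 | 2,4,6-trimethoxyphenol | COc1cc(OC)c(O)c(OC)c1 | starting material
2 | 4-fluoro-2,6-dimethoxybenzaldehyde | COc1cc(F)cc(OC)c1C=O | starting material
3 | 2,6-dimethoxy-4-(2,4,6-trimethoxyphenoxy)benzaldehyde | COc1cc(OC)c(Oc2cc(OC)c(C=O)c(OC)c2)c(OC)c1 | intermediate
4 | 2,6-dimethoxy-4-(2,4,6-trimethoxyphenoxy)phenyl formate | COc1cc(OC)c(Oc2cc(OC)c(OC=O)c(OC)c2)c(OC)c1 | intermediate
5 | 2,6-dimethoxy-4-(2,4,6-trimethoxyphenoxy)phenol | COc1cc(OC)c(Oc2cc(OC)c(O)c(OC)c2)c(OC)c1 | intermediate
6 | 5-fluoro-1,2,3-trimethoxybenzene | COc1cc(F)cc(OC)c1OC | starting material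
7 | 6-fluoro-2,3,4-trimethoxybenzaldehyde | COc1cc(F)c(C=O)c(OC)c1OC | intermediate
8 | 6-[2,6-dimethoxy-4-(2,4,6-trimethoxyphenoxy)phenoxy]-2,3,4-trimethoxybenzaldehyde | COc1cc(OC)c(Oc2cc(OC)c(Oc3cc(OC)c(OC)c(OC)c3C=O)c(OC)c2)c(OC)c1 | intermediate
9 | 6-[2,6-dimethoxy-4-(2,4,6-trimethoxyphenoxy)phenoxy]-2,3,4-trimethoxyphenyl formate | COc1cc(OC)c(Oc2cc(OC)c(Oc3cc(OC)c(OC)c(OC)c3OC=O)c(OC)c2)c(OC)c1 | intermediate
10 | 6-[2,6-dimethoxy-4-(2,4,6-trimethoxyphenoxy)phenoxy]-2,3,4-trimethoxyphenol | COc1cc(OC)c(Oc2cc(OC)c(Oc3cc(OC)c(OC)c(OC)c3O)c(OC)c2)c(OC)c1 | intermediate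
11 | 1,5-difluoro-3-methoxy-2-nitrobenzene | COc1cc(F)cc(F)c1[N+](=O)[O-] | starting material
12 | 3,4,5-trimethoxyphenol | COc1cc(O)cc(OC)c1OC | starting material
13 | 1-[2,6-dimethoxy-4-(2,4,6-trimethoxyphenoxy)phenoxy]-2-(3-fluoro-5-methoxy-4-nitrophenoxy)-3,4,5-trimethoxybenzene | COc1cc(OC)c(Oc2cc(OC)c(Oc3cc(OC)c(OC)c(OC)c3Oc3cc(F)c([N+](=O)[O-])c(OC)c3)c(OC)c2)c(OC)c1 | intermediate
14 | 1-[2,6-dimethoxy-4-(2,4,6-trimethoxyphenoxy)phenoxy]-3,4,5-trimethoxy-2-[3-methoxy-4-nitro-5-(3,4,5-trimethoxyphenoxy)phenoxy]benzene | COc1cc(OC)c(Oc2cc(OC)c(Oc3cc(OC)c(OC)c(OC)c3Oc3cc(OC)c([N+](=O)[O-])c(Oc4cc(OC)c(OC)c(OC)c4)c3)c(OC)c2)c(OC)c1 | intermediate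
15 | 4-{2-[2,6-dimethoxy-4-(2,4,6-trimethoxyphenoxy)phenoxy]-4,5,6-trimethoxyphenoxy}-2-methoxy-6-(3,4,5-trimethoxyphenoxy)aniline | COc1cc(OC)c(Oc2cc(OC)c(Oc3cc(OC)c(OC)c(OC)c3Oc3cc(OC)c(N)c(Oc4cc(OC)c(OC)c(OC)c4)c3)c(OC)c2)c(OC)c1 | intermediate
16 | 4-{2-[2,6-dimethoxy-4-(2,4,6-trimethoxyphenoxy)phenoxy]-4,5,6-trimethoxyphenoxy}-2-methoxy-6-(3,4,5-trimethoxyphenoxy)benzenediazonium hydrogensulfate | COc1cc(OC)c(Oc2cc(OC)c(Oc3cc(OC)c(OC)c(OC)c3Oc3cc(OC)c([N+]#N)c(Oc4cc(OC)c(OC)c(OC)c4)c3)c(OC)c2)c(OC)c1.OS(=O)(=O)[O-] | intermediate
17 | 4-{2-[2,6-dimethoxy-4-(2,4,6-trimethoxyphenoxy)phenoxy]-4,5,6-trimethoxyphenoxy}-2-methoxy-6-(3,4,5-trimethoxyphenoxy)phenol | COc1cc(OC)c(Oc2cc(OC)c(Oc3cc(OC)c(OC)c(OC)c3Oc3cc(OC)c(O)c(Oc4cc(OC)c(OC)c(OC)c4)c3)c(OC)c2)c(OC)c1 | intermediate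
18 | 5-{2-[2,6-dihydroxy-4-(2,4,6-trihydroxyphenoxy)phenoxy]-4,5,6-trihydroxyphenoxy}-3-(3,4,5-trihydroxyphenoxy)benzene-1,2-diol | Oc1cc(O)c(Oc2cc(O)c(Oc3cc(O)c(O)c(O)c3Oc3cc(O)c(O)c(Oc4cc(O)c(O)c(O)c4)c3)c(O)c2)c(O)c1 | target

## Step count and risks

Total step count: 9. Longest linear sequence: 8 (steps 1, 2, 4, 5, 6, 7, 8, 9, from compound 1); step 3 is a one-step branch.

**Step 6 (key step).**
- What may go wrong: loss of positional control in the first stage. The two fluorines differ little electronically. The nitro group of 11 is flanked by methoxy and fluorine and is twisted out of the ring plane, which weakens its resonance activation of the para carbon more than its inductive activation of the ortho carbon. Attack of the ring C phenoxide at the ortho carbon, or a second substitution by the same phenoxide, would therefore consume the trimer. At 90 °C, displacement of the crowded nitro group or of the methoxy group could also compete.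
- Fallback: the order is reversed and the two bonds are made in separate flasks, starting from 11 and 12. The potassium salt of 12 (from KOtBu) reacts with 11 in toluene at 0 to 25 °C. In this non-polar medium the potassium ion bridges the nitro oxygen and the phenoxide, which directs substitution to the ortho fluorine and should give 5-fluoro-1-methoxy-2-nitro-3-(3,4,5-trimethoxyphenoxy)benzene F1. Its constitution can be checked before any trimer is used. Phenol 10 then displaces the one remaining fluorine, para to nitro, with Cs2CO3 in DMSO at 80 °C, where no positional choice is left. The route is rejoined at 14.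

**Step 4.**
- What may go wrong: slow substitution, because the methoxy group para to fluorine raises the energy of the Meisenheimer complex and the phenoxide of 5 has two ortho substituents. Long heating in base may also degrade the aldehyde.
- Fallback: ring C is activated by nitro instead of formyl, starting from 5 and 6. Nitration of 6 (HNO3, AcOH, 0 °C) can occur only at the two equivalent positions and gives 1-fluoro-3,4,5-trimethoxy-2-nitrobenzene F2. Phenol 5 displaces its fluorine (K2CO3, DMF, 60 °C) to give 1-[2,6-dimethoxy-4-(2,4,6-trimethoxyphenoxy)phenoxy]-3,4,5-trimethoxy-2-nitrobenzene F3. Hydrogenation over Pd/C gives 6-[2,6-dimethoxy-4-(2,4,6-trimethoxyphenoxy)phenoxy]-2,3,4-trimethoxyaniline F4. Diazotisation (NaNO2, H2SO4) gives 6-[2,6-dimethoxy-4-(2,4,6-trimethoxyphenoxy)phenoxy]-2,3,4-trimethoxybenzenediazonium hydrogensulfate F5, which is hydroxylated with Cu(NO3)2 and Cu2O in water. The route is rejoined at 10. Both ortho positions of ring B are blocked by methoxy groups, so radical cyclisation is less of a concern here than in step 8.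

**Step 8.**
- What may go wrong: several side reactions compete with hydroxylation.
  - Cyclisation of the aryl radical onto a free ortho position of ring E (Pschorr-type closure to a dibenzofuran).
  - Hydrogen-atom abstraction from the co-solvent, which replaces the diazonium group by hydrogen.
  - Azo coupling of the diazonium ion with the electron-rich ring A.
  - Poor solubility of the large diazonium salt in the aqueous medium.
- Fallback: the oxygen is introduced by cross-coupling instead of radical capture; the fallback sets out from 15. Diazonium salt 16, made from 15 as before, is treated with aqueous KI. Iodine transfer to the aryl radical is among the fastest trapping reactions and needs no copper. It gives 1-[2,6-dimethoxy-4-(2,4,6-trimethoxyphenoxy)phenoxy]-2-[4-iodo-3-methoxy-5-(3,4,5-trimethoxyphenoxy)phenoxy]-3,4,5-trimethoxybenzene F6. Palladium-catalysed hydroxylation of F6 (Pd2(dba)3 as zerovalent palladium source, tBuXPhos, KOH, 1,4-dioxane/H2O, 100 °C) rejoins the route at 17.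

**Step 9.**
- What may go wrong: incomplete cleavage across twelve ether sites, leaving partly methylated material that is hard to separate from the product, and oxidative degradation of the pyrogallol and catechol units during isolation.
- Fallback: the polyphenol is not isolated directly. Starting from 17, the crude product of the BBr3 cleavage is acetylated (Ac2O, pyridine) to the trideca-acetate 5-{2-[2,6-diacetoxy-4-(2,4,6-triacetoxyphenoxy)phenoxy]-4,5,6-triacetoxyphenoxy}-3-(3,4,5-triacetoxyphenoxy)benzene-1,2-diyl diacetate F7. F7 should be air-stable and separable on silica from any partly methylated acetates. Acid-catalysed methanolysis (HCl in MeOH, argon) then releases 18 without base.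

## Further compounds

F1 | step 6 | 5-fluoro-1-methoxy-2-nitro-3-(3,4,5-trimethoxyphenoxy)benzene | COc1cc(F)cc(Oc2cc(OC)c(OC)c(OC)c2)c1[N+](=O)[O-]
F2 | step 4 | 1-fluoro-3,4,5-trimethoxy-2-nitrobenzene | COc1cc(F)c([N+](=O)[O-])c(OC)c1OC
F3 | step 4 | 1-[2,6-dimethoxy-4-(2,4,6-trimethoxyphenoxy)phenoxy]-3,4,5-trimethoxy-2-nitrobenzene | COc1cc(OC)c(Oc2cc(OC)c(Oc3cc(OC)c(OC)c(OC)c3[N+](=O)[O-])c(OC)c2)c(OC)c1
F4 | step 4 | 6-[2,6-dimethoxy-4-(2,4,6-trimethoxyphenoxy)phenoxy]-2,3,4-trimethoxyaniline | COc1cc(OC)c(Oc2cc(OC)c(Oc3cc(OC)c(OC)c(OC)c3N)c(OC)c2)c(OC)c1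
F5 | step 4 | 6-[2,6-dimethoxy-4-(2,4,6-trimethoxyphenoxy)phenoxy]-2,3,4-trimethoxybenzenediazonium hydrogensulfate | COc1cc(OC)c(Oc2cc(OC)c(Oc3cc(OC)c(OC)c(OC)c3[N+]#N)c(OC)c2)c(OC)c1.OS(=O)(=O)[O-]
F6 | step 8 | 1-[2,6-dimethoxy-4-(2,4,6-trimethoxyphenoxy)phenoxy]-2-[4-iodo-3-methoxy-5-(3,4,5-trimethoxyphenoxy)phenoxy]-3,4,5-trimethoxybenzene | COc1cc(OC)c(Oc2cc(OC)c(Oc3cc(OC)c(OC)c(OC)c3Oc3cc(OC)c(I)c(Oc4cc(OC)c(OC)c(OC)c4)c3)c(OC)c2)c(OC)c1
F7 | step 9 | 5-{2-[2,6-diacetoxy-4-(2,4,6-triacetoxyphenoxy)phenoxy]-4,5,6-triacetoxyphenoxy}-3-(3,4,5-triacetoxyphenoxy)benzene-1,2-diyl diacetate | CC(=O)Oc1cc(OC(C)=O)c(Oc2cc(OC(C)=O)c(Oc3cc(OC(C)=O)c(OC(C)=O)c(OC(C)=O)c3Oc3cc(OC(C)=O)c(OC(C)=O)c(Oc4cc(OC(C)=O)c(OC(C)=O)c(OC(C)=O)c4)c3)c(OC(C)=O)c2)c(OC(C)=O)c1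
A1 | alternative 1 | dimethyl 5-[4-(benzyloxy)-3,5-dimethoxyphenoxy]-2,4,6-trihydroxybenzene-1,3-dicarboxylate | COC(=O)c1c(O)c(C(=O)OC)c(O)c(Oc2cc(OC)c(OCc3ccccc3)c(OC)c2)c1O
A2 | alternative 1 | dimethyl 2-[4-(benzyloxy)-3,5-dimethoxyphenoxy]propanedioate | COC(=O)C(Oc1cc(OC)c(OCc2ccccc2)c(OC)c1)C(=O)OC
A3 | alternative 1 | dimethyl 3-oxopentanedioate | COC(=O)CC(=O)CC(=O)OC
A4 | alternative 2 | 5-[2,6-dimethoxy-4-(2,4,6-trimethoxyphenoxy)phenoxy]-2,3-dimethoxybenzene-1,4-diol | COc1c(O)cc(Oc2c(OC)cc(Oc3c(OC)cc(OC)cc3OC)cc2OC)c(O)c1OC
A5 | alternative 2 | racemic 4-hydroxy-2,3-dimethoxy-4-[(E)-2-{2,6-dimethoxy-4-(2,4,6-trimethoxyphenoxy)phenoxy}ethenyl]cyclobut-2-en-1-one | COC1=C(OC)C(O)(/C=C/Oc2c(OC)cc(Oc3c(OC)cc(OC)cc3OC)cc2OC)C1=O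
A6 | alternative 2 | dimethyl squarate (3,4-dimethoxycyclobut-3-ene-1,2-dione) | COC1=C(OC)C(=O)C1=O
A7 | alternative 3 | 3,4-dimethoxy-5-(3,4,5-trimethoxyphenoxy)phenol | COc1cc(O)cc(Oc2cc(OC)c(OC)c(OC)c2)c1OC
A8 | alternative 3 | 2,3-dimethoxycyclobut-2-en-1-one | COC1=C(OC)C(=O)C1
A9 | alternative 3 | 5-(ethynyloxy)-1,2,3-trimethoxybenzene | COc1cc(OC#C)cc(OC)c1OC
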